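**Plan**

- Labels: the lactone is O1, C2 (C=O), C3, C4, C5. Ring A is the dimethoxyphenyl ring on the C4 benzyl group. Ring B is the catechol ring C1'–C6', joined to C3 through C7'.
- Retrosynthesis, ring B: the catechol is taken back to its keto tautomer (a cyclohex-4-ene-1,2-dione) and then to a cis-diol carbonate. Cutting C2'–C3' and C4'–C5' leaves vinylene carbonate (C3', C4' and both oxygens) and a butadiene (C1', C2', C5', C6') carried on C7'.
- Retrosynthesis, remainder: the C3–C7' bond is cut (enolate alkylation with 2-(bromomethyl)buta-1,3-diene), and the (R)-4-benzyl lactone goes back to a Stobbe half-ester from 3,4-dimethoxybenzaldehyde and dimethyl succinate.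
- Forward order: ring A is bought, the lactone closes in step 3, the diene is attached in step 6, the ring B carbocycle closes in step 7 and is aromatised in step 9.
- Stereochemistry: C4 comes from asymmetric hydrogenation (catalyst control). C3 comes from alkylation anti to the C4 benzyl group (substrate control, also the thermodynamic trans arrangement). The two carbinol centres made in step 7 are temporary.
- Enabling feature: ring B is a 4-alkylcatechol whose adjacent oxygenated carbons C3'/C4' match a symmetric two-carbon dienophile, so no regiochemical question arises and the catechol is never protected.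

Key step: step 7

Assumption: the (S,S) enantiomer of Me-DuPhos is assigned to the (R) acid by analogy with rhodium–DuPhos hydrogenations of itaconates and dehydroamino acids; if the sense proves opposite, the (R,R) ligand is used and nothing else changes.

**Route**

Step 1
Reactants: 1 3,4-dimethoxybenzaldehyde; 2 dimethyl succinate
Product: 4 (E)-4-(3,4-dimethoxyphenyl)-3-(methoxycarbonyl)but-3-enoic acid, via paraconate lactone 3 (not isolated)
Conditions: NaOMe (1.5 equiv), MeOH, reflux; then aq. HCl
Reagents that add atoms: none
Why: Stobbe condensation, in which the succinate enolate adds to the aldehyde, the aldolate lactonises to 3 and base-induced ring opening (E1cB) gives the half-ester carboxylate irreversibly, the E alkene (aryl trans to the ester) being the expected isomer for aromatic aldehydes.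

Step 2
Reactants: 4 (E)-4-(3,4-dimethoxyphenyl)-3-(methoxycarbonyl)but-3-enoic acid
Product: 5 (R)-4-(3,4-dimethoxyphenyl)-3-(methoxycarbonyl)butanoic acid
Conditions: H2 (5 bar), [Rh(cod)((S,S)-Me-DuPhos)]BF4 (0.5 mol%), NaOMe (0.1 equiv), MeOH, 25 °C
Reagents that add atoms: none
Why: Rhodium-catalysed asymmetric hydrogenation of a Stobbe-type itaconate half-ester, in which carboxylate and alkene chelate the cationic rhodium–bisphospholane centre so that H2 is delivered to one enantioface and the future C4 stereocentre is set as R by the ligand, while arene, ester and ethers are untouched.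

Step 3
Reactants: 5 (R)-4-(3,4-dimethoxyphenyl)-3-(methoxycarbonyl)butanoic acid
Product: 7 (R)-4-(3,4-dimethoxybenzyl)dihydrofuran-2(3H)-one, via potassium hydroxy-carboxylate 6 (not isolated)
Conditions: KOH (1.0 equiv), EtOH; CaCl2 (2 equiv), NaBH4 (4 equiv), EtOH, −10 °C to rt; then 3 M HCl, rt
Reagents that add atoms: none
Why: Chemoselective ester reduction by Ca(BH4)2 formed in the flask, which leaves the potassium carboxylate alone, followed by acid-promoted lactonisation of the γ-hydroxy acid; the stereocentre ends up β to the carbonyl, where it cannot epimerise.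

Step 4
Reactants: 8 3-methyl-2,5-dihydrothiophene 1,1-dioxide (3-methyl-3-sulfolene)
Product: 9 3-(bromomethyl)-2,5-dihydrothiophene 1,1-dioxide
Conditions: NBS (1.05 equiv), (PhCO2)2 (5 mol%), CHCl3, reflux; recrystallisation
Reagents that add atoms: N-bromosuccinimide, O=C1CCC(=O)N1Br
Why: Wohl–Ziegler allylic bromination, in which the electrophilic bromine atom abstracts hydrogen from the methyl group in preference to the ring CH2 groups, which are deactivated by the adjacent sulfone.

Step 5
Reactants: 9 3-(bromomethyl)-2,5-dihydrothiophene 1,1-dioxide
Product: 10 2-(bromomethyl)buta-1,3-diene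
Conditions: neat, hydroquinone (1 mol%), 170 °C, ca. 100 mbar, distillate collected at −78 °C and used at once
Reagents that add atoms: none
Why: Thermal cheletropic extrusion of SO2 from a 3-sulfolene (retro-[4+1]), with the volatile diene leaving the hot zone as it forms so that it does not oligomerise there.

Step 6
Reactants: 7 (R)-4-(3,4-dimethoxybenzyl)dihydrofuran-2(3H)-one; 10 2-(bromomethyl)buta-1,3-diene
Product: 12 (3R,4R)-4-(3,4-dimethoxybenzyl)-3-(2-methylidenebut-3-en-1-yl)dihydrofuran-2(3H)-one, via lithium enolate 11 (not isolated)
Conditions: LiN(SiMe3)2 (1.1 equiv), THF, −78 °C; then 10 (1.5 equiv) in THF, −78 to −40 °C; aq. NH4Cl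
Reagents that add atoms: none
Why: Lactone enolate alkylation with an allylic bromide (direct and allylic displacement give the same product), the electrophile approaching the enolate face anti to the C4 benzyl group so that C3 is set as R, trans to C4, as is standard for dibenzylbutyrolactone lignans.

Step 7
Reactants: 12 (3R,4R)-4-(3,4-dimethoxybenzyl)-3-(2-methylidenebut-3-en-1-yl)dihydrofuran-2(3H)-one; 13 vinylene carbonate
Product: 14 (3R,4R)-4-(3,4-dimethoxybenzyl)-3-[(cis-2-oxo-3a,4,7,7a-tetrahydro-1,3-benzodioxol-5-yl)methyl]dihydrofuran-2(3H)-one (both cis-fused diastereomers)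
Conditions: 13 (10 equiv), BHT (2 mol%), o-xylene, sealed tube, 170 °C; excess 13 removed under reduced pressure
Reagents that add atoms: none
Why: A thermal, concerted, suprafacial [4+2] cycloaddition joins the two termini of the 2-substituted butadiene of 12 to the two alkene carbons of 13, forming the C2'–C3' and C4'–C5' bonds in one event; the closest known reactions are the sealed-tube Diels–Alder additions of vinylene carbonate to isoprene and 2,3-dimethylbutadiene. The six-membered carbocycle that becomes ring B closes by this intermolecular cycloaddition (a [4+2] annulation, not the cyclisation of a tethered chain) and is cis-fused to the dioxolanone because the Z geometry locked in the five-membered dienophile is transferred suprafacially. The two new carbinol stereocentres are therefore cis to each other by mechanism, while their sense relative to C3 and C4 is left uncontrolled, since the nearest stereocentre is remote from the diene and both diastereomers converge once the ring is aromatised. No regioselectivity is needed because the two carbons of 13 are equivalent, so the oxygens necessarily end up on adjacent carbons meta and para to C1'. The selectivity that matters is cross-cycloaddition over diene dimerisation and dienophile polymerisation, which a large excess of the thermally robust dienophile and a radical inhibitor should secure. The lactone, the aryl methyl ethers and the C3 stereocentre have no pathway for change under neutral thermal conditions.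

Step 8
Reactants: 14 cycloadduct carbonate (both diastereomers)
Product: 15 (3R,4R)-3-[(cis-4,5-dihydroxycyclohex-1-en-1-yl)methyl]-4-(3,4-dimethoxybenzyl)dihydrofuran-2(3H)-one (both diastereomers)
Conditions: K2CO3 (0.2 equiv), MeOH, 0 °C to rt; then 1 M HCl to pH 3
Reagents that add atoms: none
Why: Base-catalysed transesterification of the strained five-membered cyclic carbonate with methanol releases the cis-diol, while the γ-lactone is favoured over its hydroxy methyl ester and any that opens should reclose on the acidic quench, and C3 stays in the thermodynamic trans arrangement.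

Step 9
Reactants: 15 cis-diol (both diastereomers)
Product: 18 3'-O-demethylarctigenin, via bis(alkoxysulfonium) dichloride 16 (not isolated), via ene-dione 17 (not isolated)
Conditions: (COCl)2 (2.5 equiv), DMSO (5 equiv), CH2Cl2, −78 °C; 15; then Et3N (8 equiv), −78 to 0 °C; degassed aq. NaH2PO4, under Ar
Reagents that add atoms: none
Why: Double Swern oxidation, in which both alkoxysulfonium groups collapse through their ylides to the cyclohex-4-ene-1,2-dione 17; this is the keto tautomer of the catechol and should enolise twice under Et3N, driven by aromatisation, which erases the carbinol centres so that both diastereomers give the same product.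

**Compound list**

1 | 3,4-dimethoxybenzaldehyde | COc1ccc(C=O)cc1OC | starting material
2 | dimethyl succinate | COC(=O)CCC(=O)OC | starting material
3 | methyl 2-(3,4-dimethoxyphenyl)-5-oxotetrahydrofuran-3-carboxylate (paraconate lactone, racemic diastereomer mixture) | COC(=O)C1CC(=O)OC1c1ccc(OC)c(OC)c1 | intermediate
4 | (E)-4-(3,4-dimethoxyphenyl)-3-(methoxycarbonyl)but-3-enoic acid | COc1ccc(/C=C(\CC(=O)O)C(=O)OC)cc1OC | intermediate
5 | (R)-4-(3,4-dimethoxyphenyl)-3-(methoxycarbonyl)butanoic acid | COc1ccc(C[C@H](CC(=O)O)C(=O)OC)cc1OC | intermediate
6 | potassium (R)-3-(3,4-dimethoxybenzyl)-4-hydroxybutanoate | COc1ccc(C[C@@H](CO)CC(=O)[O-])cc1OC.[K+] | intermediate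
7 | (R)-4-(3,4-dimethoxybenzyl)dihydrofuran-2(3H)-one | COc1ccc(C[C@H]2COC(=O)C2)cc1OC | intermediate
8 | 3-methyl-2,5-dihydrothiophene 1,1-dioxide (3-methyl-3-sulfolene) | CC1=CCS(=O)(=O)C1 | starting material
9 | 3-(bromomethyl)-2,5-dihydrothiophene 1,1-dioxide | BrCC1=CCS(=O)(=O)C1 | intermediate
10 | 2-(bromomethyl)buta-1,3-diene | C=CC(=C)CBr | intermediate
11 | lithium enolate of 7 (lithium (R)-3-(3,4-dimethoxybenzyl)-2,3-dihydrofuran-5-olate) | COc1ccc(C[C@H]2COC(O[Li])=C2)cc1OC | intermediate
12 | (3R,4R)-4-(3,4-dimethoxybenzyl)-3-(2-methylidenebut-3-en-1-yl)dihydrofuran-2(3H)-one | COc1ccc(C[C@H]2COC(=O)[C@@H]2CC(=C)C=C)cc1OC | intermediate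
13 | vinylene carbonate (1,3-dioxol-2-one) | O=C1OC=CO1 | starting material
14 | (3R,4R)-4-(3,4-dimethoxybenzyl)-3-{[(3aS,7aR)-2-oxo-3a,4,7,7a-tetrahydro-1,3-benzodioxol-5-yl]methyl}dihydrofuran-2(3H)-one (drawn; the (3aR,7aS) diastereomer forms alongside and is carried with it) | COc1ccc(C[C@H]2COC(=O)[C@@H]2CC2=CC[C@H]3OC(=O)O[C@H]3C2)cc1OC | intermediate
15 | (3R,4R)-3-{[(4R,5S)-4,5-dihydroxycyclohex-1-en-1-yl]methyl}-4-(3,4-dimethoxybenzyl)dihydrofuran-2(3H)-one (drawn; the (4S,5R) diastereomer is carried with it) | COc1ccc(C[C@H]2COC(=O)[C@@H]2CC2=CC[C@@H](O)[C@@H](O)C2)cc1OC | intermediate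
16 | bis(dimethylsulfonio) ether of 15, dichloride (one diastereomer drawn) | COc1ccc(C[C@H]2COC(=O)[C@@H]2CC2=CC[C@@H](O[S+](C)C)[C@@H](O[S+](C)C)C2)cc1OC.[Cl-].[Cl-] | intermediate
17 | (3R,4R)-4-(3,4-dimethoxybenzyl)-3-[(4,5-dioxocyclohex-1-en-1-yl)methyl]dihydrofuran-2(3H)-one | COc1ccc(C[C@H]2COC(=O)[C@@H]2CC2=CCC(=O)C(=O)C2)cc1OC | intermediate
18 | 3'-O-demethylarctigenin, (3R,4R)-3-(3,4-dihydroxybenzyl)-4-(3,4-dimethoxybenzyl)dihydrofuran-2(3H)-one | COc1ccc(C[C@H]2COC(=O)[C@@H]2Cc2ccc(O)c(O)c2)cc1OC | target

**Step count**

Total steps: 9. Longest linear sequence: 7 steps (1, 2, 3, 6, 7, 8, 9) from 3,4-dimethoxybenzaldehyde; the diene branch (steps 4 and 5) joins at step 6.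

**Steps most likely to fail**

Step 7. Dimerisation or oligomerisation of the diene may outrun cycloaddition with the weakly activated dienophile, so that the advanced lactone is consumed in tar, or prolonged heating may erode the material. The fallback moves the cycloaddition to the cheap fragment. It sets out from sulfolene 9, which is heated with a large excess of vinylene carbonate 13 (BHT, sealed tube, 150–160 °C). Diene 10 is then released slowly by SO2 loss and trapped as it forms, giving racemic cis-5-(bromomethyl)-3a,4,7,7a-tetrahydro-1,3-benzodioxol-2-one F1. Lithium enolate 11, made from lactone 7 as in step 6, is alkylated with this allylic bromide (LiN(SiMe3)2, THF, −78 °C), anti to the C4 benzyl group. Because the bromide is racemic, this gives the same pair of diastereomers, and the fallback returns to the route at 14.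

Step 9. The emerging catechol may be intercepted by electrophilic sulfonium species (ortho-methylthiomethylation or methylthiomethyl ether formation), or oxidation may stall after one alcohol and the ketol dehydrate to a monophenol. The fallback uses an oxidant without electrophilic sulfur and accepts over-oxidation on purpose. It sets out from diol 15, which is treated with 2-iodoxybenzoic acid (4 equiv, DMSO, rt). This reagent oxidises 1,2-diols to 1,2-diones without glycol cleavage and takes the resulting catechol on to (3R,4R)-4-(3,4-dimethoxybenzyl)-3-[(3,4-dioxocyclohexa-1,5-dien-1-yl)methyl]dihydrofuran-2(3H)-one F2. Aqueous Na2S2O4 added to the same flask reduces the ortho-quinone back to the catechol, and the fallback returns at 18.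

Step 6. The labile bromodiene may polymerise in the basic medium before it is captured, leaving the enolate to be quenched or to equilibrate towards dialkylation. The fallback builds the diene on the lactone from a stable electrophile. It sets out from lactone 7 (as enolate 11), which is alkylated with 2,3-dibromopropene (LiN(SiMe3)2, THF, −78 °C) to give (3R,4R)-3-(2-bromoprop-2-en-1-yl)-4-(3,4-dimethoxybenzyl)dihydrofuran-2(3H)-one F3. A Stille coupling with tributyl(vinyl)stannane (Pd(PPh3)4, a zerovalent palladium catalyst, toluene, 90 °C) then installs the vinyl group under neutral conditions, and the fallback returns at 12.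

**Further compounds**

F1 | step 7 | racemic cis-5-(bromomethyl)-3a,4,7,7a-tetrahydro-1,3-benzodioxol-2-one (one enantiomer drawn) | BrCC1=CC[C@H]2OC(=O)O[C@H]2C1
F2 | step 9 | (3R,4R)-4-(3,4-dimethoxybenzyl)-3-[(3,4-dioxocyclohexa-1,5-dien-1-yl)methyl]dihydrofuran-2(3H)-one | COc1ccc(C[C@H]2COC(=O)[C@@H]2CC2=CC(=O)C(=O)C=C2)cc1OC
F3 | step 6 | (3R,4R)-3-(2-bromoprop-2-en-1-yl)-4-(3,4-dimethoxybenzyl)dihydrofuran-2(3H)-one | COc1ccc(C[C@H]2COC(=O)[C@@H]2CC(Br)=C)cc1OC
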